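**The leftover.** Start from what G and X do not hold. In the zeta run at 4.00 h they read 18.6% and 28.9% of the charge, so 52.5% sits in species nobody read.

| setting | beta | zeta | flask |
|---|---|---|---|
| Z | 0.10 M | 0.050 M | 0.10 M |
| remark | the very flask that is asked about, followed so far | run made earlier |  |
| time |  |  | 4.0 h |

- beta (time / min: G / %, X / %): 4.00: 0.8, 1.0; 10.0: 2.3, 2.6; 20.0: 5.8, 9.6; 30.0: 10.6, 16.1
- zeta (time / h: G / %, X / %): 0.500: 14.2, 22.3; 1.33: 18.2, 28.8; 2.50: 18.7, 28.4; 4.00: 18.6, 28.9

(readings scatter by 0.5 percentage points)

- share of G in G plus X at 8.0 min
- share of G in G plus X at 40 min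
- share of G in G plus X at 4.0 h
- which of G and X there is more of at 4.0 h

- given per volume of solution although it is solid: Z
- the numbers in the tables scatter by 0.5 percentage points (one standard deviation)
- steps that have been proposed: L <-> D; L -> G; L -> X; D -> J; Z <-> L
- at the start none of Z is in solution

**The count.** Count turnovers at the fork. G and X are proposed as parallel steps out of L, so if both are first order in L, each L leaving by either step has one fixed chance of becoming G. Call this the branch share, the selectivity of the fork: G over G plus X, here from the last zeta reading, 39.2%. That is my own reckoning. The beta flask, with twice the charge, reads 39.7% at 30.0 min.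

**On your return.** At 30.0 min the beta flask holds 10.6% G and 16.1% X. Expect the same share there at each asked time, and X ahead, since the share is below half.

**Leave alone.** Do not correct the share for the beta reading at 4.00 min: its 44.4% rests on 1.80% of G plus X, and each reading scatters by 0.5 percentage points.

**The forecast.** It gives 39.2%, 39.1% and 39.1%, with X ahead, on the ground that “if both steps have the same order in L, their ratio is simply k_G/k_X, whatever the dissolution and the D/J side route are doing”.

**The result.** The beta flask gives 39.5%, 39.5% and 39.5%, with X ahead.

    L ⇌ D (K = 0.860, k = 0.00320 /s)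
    L → G (k = 3.00 × 10⁻⁴ /s)
    L → X (k = 4.60 × 10⁻⁴ /s)
    D → J (k = 0.00140 /s)
    Z ⇌ L, rate k5*(cs5 - [L]) while solid is left; crystals form when [L] > cs5 (solubility = 0.0700 M, k = 0.00110 /s)

**The use.** The rate constant of the G step over that of the X step is 0.652. Apply the branch share of 39.2% to this flask: its 18.4% of G implies 28.5% of X, and it holds 28.1%. Apply it to the neighbour flask with 2.50 times the charge: its 18.4% of G implies 28.5% of X, and at 4.00 h it holds 28.1%.

All runs come from a simulation for an exercise, and the scatter is random.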